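**Retrosynthetic overview** (ring A = central coumarin, ring B = 8‑linked 7‑hydroxycoumarin, ring C = 3‑oxy‑linked 7‑hydroxycoumarin)
1. Removing the acetyl and benzyl groups leads back to a protected tricoumarin. Ring C is cut at C3=C4 and the lactone C–O: a Perkin (aldol‑type) condensation of a bicoumarinyl‑oxyacetic acid with 2,4‑dihydroxybenzaldehyde, the key C–C bond that joins the two fragments.
2. The oxyacetic acid comes from a Suzuki coupling (ring A C6 to ring B C8) of a ring A 6‑boronate carrying the OCH2CO2tBu arm with 7‑benzyloxy‑8‑iodocoumarin.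
3. Ring A: Pechmann condensation of 4‑bromoresorcinol with malic acid. Ring B: umbelliferone, iodinated at C8 and benzylated.
4. Ring order: ring A pyranone first (step 1), ring B pyranone bought in with umbelliferone, ring C pyranone last (step 8).

Assumption: the SMILES has no stereocentre and defines no sense for the biaryl axis, so the target is treated as achiral and no enantiocontrol is needed.

**Step 1**
Reactants: 1 4‑bromoresorcinol (4‑bromobenzene‑1,3‑diol); 2 (±)‑malic acid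
Product: 4 6‑bromo‑7‑hydroxy‑2H‑chromen‑2‑one, via 3‑oxopropanoic acid 3 (not isolated)
Conditions: conc. H2SO4, 115 °C, 2 h; then ice‑water, filter
Reagents that add atoms: none
Why: Pechmann condensation in which sulfuric acid decarbonylates malic acid to formylacetic acid 3, which attacks 1 at C6 (para to one hydroxyl, ortho to the other, the only unhindered activated site) and lactonises with the neighbouring hydroxyl to give the 6‑bromo‑7‑hydroxy pattern, with no stereocentre formed.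

**Step 2**
Reactants: 4 6‑bromo‑7‑hydroxy‑2H‑chromen‑2‑one
Product: 5 tert‑butyl 2‑[(6‑bromo‑2‑oxo‑2H‑chromen‑7‑yl)oxy]acetate
Conditions: tert‑butyl bromoacetate (1.2 equiv), K2CO3 (1.5 equiv), DMF, 50 °C
Reagents that add atoms: tert‑butyl bromoacetate, BrCC(=O)OC(C)(C)C
Why: Williamson ether synthesis on the acidic 7‑hydroxyl with an activated alpha‑bromo ester, the carbonate leaving the lactone intact and the tert‑butyl ester being chosen because it survives the later aqueous base.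

**Step 3**
Reactants: 5 tert‑butyl 2‑[(6‑bromo‑2‑oxo‑2H‑chromen‑7‑yl)oxy]acetate
Product: 6 tert‑butyl 2‑{[2‑oxo‑6‑(4,4,5,5‑tetramethyl‑1,3,2‑dioxaborolan‑2‑yl)‑2H‑chromen‑7‑yl]oxy}acetate
Conditions: B2pin2 (1.3 equiv), PdCl2(dppf) (4 mol %), KOAc (3 equiv), 1,4‑dioxane, 90 °C
Reagents that add atoms: bis(pinacolato)diboron, CC1(C)OB(OC1(C)C)B1OC(C)(C)C(C)(C)O1
Why: Miyaura borylation (oxidative addition of the C–Br bond to zerovalent palladium, acetate‑assisted transmetalation) under conditions that spare the lactone and the ester, boron being placed on the ring A partner because its single ortho oxygen makes it resistant to protodeboronation.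

**Step 4**
Reactants: 7 umbelliferone (7‑hydroxy‑2H‑chromen‑2‑one)
Product: 8 7‑hydroxy‑8‑iodo‑2H‑chromen‑2‑one
Conditions: I2 (1.0 equiv), KI, 20% aq. NH3, 0 °C to rt, slow addition; then dil. HCl to pH 4
Reagents that add atoms: iodine, [I][I]
Why: Electrophilic aromatic iodination of the 7‑phenoxide, which directs to C8, the most nucleophilic ortho position of umbelliferone (the site also taken in its Mannich, formylation and Claisen chemistry), one equivalent of iodine limiting 6,8‑diiodination.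

**Step 5**
Reactants: 8 7‑hydroxy‑8‑iodo‑2H‑chromen‑2‑one
Product: 9 7‑(benzyloxy)‑8‑iodo‑2H‑chromen‑2‑one
Conditions: BnBr (1.2 equiv), K2CO3 (1.5 equiv), DMF, rt to 50 °C
Reagents that add atoms: benzyl bromide, BrCc1ccccc1
Why: Williamson benzylation of the phenol, giving an ether that is stable to the coupling base, to TFA and to hot acetic anhydride.

**Step 6**
Reactants: 6 tert‑butyl 2‑{[2‑oxo‑6‑(4,4,5,5‑tetramethyl‑1,3,2‑dioxaborolan‑2‑yl)‑2H‑chromen‑7‑yl]oxy}acetate (1.2 equiv); 9 7‑(benzyloxy)‑8‑iodo‑2H‑chromen‑2‑one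
Product: 10 tert‑butyl 2‑({6‑[7‑(benzyloxy)‑2‑oxo‑2H‑chromen‑8‑yl]‑2‑oxo‑2H‑chromen‑7‑yl}oxy)acetate
Conditions: Pd(OAc)2 (5 mol %), SPhos (10 mol %), K3PO4 (3 equiv), toluene/H2O 10:1, 90 °C; then 1 M HCl wash to re‑close any opened lactone
Reagents that add atoms: none
Why: Suzuki–Miyaura cross‑coupling in which the bulky electron‑rich biarylphosphine lets palladium join the di‑ortho‑substituted iodide and the ortho‑alkoxy boronate to a tri‑ortho‑substituted biaryl whose axis carries only small oxygen groups and is not a controlled stereoelement.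

**Step 7**
Reactants: 10 tert‑butyl 2‑({6‑[7‑(benzyloxy)‑2‑oxo‑2H‑chromen‑8‑yl]‑2‑oxo‑2H‑chromen‑7‑yl}oxy)acetate
Product: 11 2‑({6‑[7‑(benzyloxy)‑2‑oxo‑2H‑chromen‑8‑yl]‑2‑oxo‑2H‑chromen‑7‑yl}oxy)acetic acid
Conditions: TFA/CH2Cl2 1:3, 0 °C to rt, 3 h
Reagents that add atoms: none
Why: Acidolysis of the tert‑butyl ester (E1 loss of isobutene) frees the acid without any base, so neither lactone is opened, and the aryl benzyl ether is stable to TFA at room temperature.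

**Step 8**
Reactants: 11 2‑({6‑[7‑(benzyloxy)‑2‑oxo‑2H‑chromen‑8‑yl]‑2‑oxo‑2H‑chromen‑7‑yl}oxy)acetic acid; 12 2,4‑dihydroxybenzaldehyde (2 equiv)
Product: 16 3‑({6‑[7‑(benzyloxy)‑2‑oxo‑2H‑chromen‑8‑yl]‑2‑oxo‑2H‑chromen‑7‑yl}oxy)‑2‑oxo‑2H‑chromen‑7‑yl acetate, via acetic mixed anhydride 13 (not isolated), via 4‑formyl‑1,3‑phenylene diacetate 14 (not isolated), via 2‑aryloxyacrylic acid 15 (not isolated)
Conditions: Ac2O (15 equiv), Et3N (4 equiv), 120 °C, 14 h, N2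
Reagents that add atoms: acetic anhydride, CC(=O)OC(C)=O
Why: Perkin (Perkin–Oglialoro) condensation in which acetic anhydride converts the acid into mixed anhydride 13 and the aldehyde into diacetate 14, the amine‑generated enolate of 13 adds intermolecularly to the aldehyde of 14 (aldol addition), loss of acetic acid gives acrylic acid 15 whose carboxyl lies cis to the aryl ring and trans‑acylates the ortho acetate to close ring C, the classical way to 3‑aryloxycoumarins, with no stereocentre formed.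

**Step 9**
Reactants: 16 3‑({6‑[7‑(benzyloxy)‑2‑oxo‑2H‑chromen‑8‑yl]‑2‑oxo‑2H‑chromen‑7‑yl}oxy)‑2‑oxo‑2H‑chromen‑7‑yl acetate
Product: 17 3‑{[6‑(7‑hydroxy‑2‑oxo‑2H‑chromen‑8‑yl)‑2‑oxo‑2H‑chromen‑7‑yl]oxy}‑2‑oxo‑2H‑chromen‑7‑yl acetate
Conditions: BCl3 (1 M in CH2Cl2, 4 equiv), pentamethylbenzene (5 equiv), CH2Cl2, −78 to −30 °C; then MeOH/H2O
Reagents that add atoms: none
Why: Lewis‑acid debenzylation in which BCl3 activates the ether oxygen and pentamethylbenzene traps the benzyl cation (Friedel–Crafts scavenging), a low‑temperature method that spares the aryl acetate, the three lactones, the diaryl ether and the C3=C4 double bonds that hydrogenolysis could reduce.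

**Step 10**
Reactants: 17 3‑{[6‑(7‑hydroxy‑2‑oxo‑2H‑chromen‑8‑yl)‑2‑oxo‑2H‑chromen‑7‑yl]oxy}‑2‑oxo‑2H‑chromen‑7‑yl acetate
Product: 18 7‑hydroxy‑8‑{7‑[(7‑hydroxy‑2‑oxo‑2H‑chromen‑3‑yl)oxy]‑2‑oxo‑2H‑chromen‑6‑yl}‑2H‑chromen‑2‑one (target, CNP0215289.0)
Conditions: conc. HCl (cat.), MeOH/THF 3:1, 55 °C, 4 h
Reagents that add atoms: none
Why: Acid‑catalysed transesterification (methanolysis) of the aryl acetate frees the last 7‑hydroxyl, the coumarin lactones and the electron‑poor aryl enol ether being stable to methanolic HCl, and the product has no stereocentre.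

**Compound list**
1 | 4‑bromoresorcinol (4‑bromobenzene‑1,3‑diol) | Oc1ccc(Br)c(O)c1 | starting material
2 | (±)‑malic acid | OC(CC(O)=O)C(O)=O | starting material
3 | 3‑oxopropanoic acid (formylacetic acid) | O=CCC(O)=O | intermediate (not isolated)
4 | 6‑bromo‑7‑hydroxy‑2H‑chromen‑2‑one | O=c1ccc2cc(Br)c(O)cc2o1 | intermediate
5 | tert‑butyl 2‑[(6‑bromo‑2‑oxo‑2H‑chromen‑7‑yl)oxy]acetate | O=c1ccc2cc(Br)c(OCC(=O)OC(C)(C)C)cc2o1 | intermediate
6 | tert‑butyl 2‑{[2‑oxo‑6‑(4,4,5,5‑tetramethyl‑1,3,2‑dioxaborolan‑2‑yl)‑2H‑chromen‑7‑yl]oxy}acetate | O=c1ccc2cc(B3OC(C)(C)C(C)(C)O3)c(OCC(=O)OC(C)(C)C)cc2o1 | intermediate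
7 | umbelliferone (7‑hydroxy‑2H‑chromen‑2‑one) | O=c1ccc2ccc(O)cc2o1 | starting material
8 | 7‑hydroxy‑8‑iodo‑2H‑chromen‑2‑one | O=c1ccc2ccc(O)c(I)c2o1 | intermediate
9 | 7‑(benzyloxy)‑8‑iodo‑2H‑chromen‑2‑one | O=c1ccc2ccc(OCc3ccccc3)c(I)c2o1 | intermediate
10 | tert‑butyl 2‑({6‑[7‑(benzyloxy)‑2‑oxo‑2H‑chromen‑8‑yl]‑2‑oxo‑2H‑chromen‑7‑yl}oxy)acetate | O=c1ccc2cc(-c3c(OCc4ccccc4)ccc4ccc(=O)oc34)c(OCC(=O)OC(C)(C)C)cc2o1 | intermediate
11 | 2‑({6‑[7‑(benzyloxy)‑2‑oxo‑2H‑chromen‑8‑yl]‑2‑oxo‑2H‑chromen‑7‑yl}oxy)acetic acid | O=c1ccc2cc(-c3c(OCc4ccccc4)ccc4ccc(=O)oc34)c(OCC(=O)O)cc2o1 | intermediate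
12 | 2,4‑dihydroxybenzaldehyde | O=Cc1ccc(O)cc1O | starting material
13 | acetic 2‑({6‑[7‑(benzyloxy)‑2‑oxo‑2H‑chromen‑8‑yl]‑2‑oxo‑2H‑chromen‑7‑yl}oxy)acetic anhydride (acetic mixed anhydride) | O=c1ccc2cc(-c3c(OCc4ccccc4)ccc4ccc(=O)oc34)c(OCC(=O)OC(C)=O)cc2o1 | intermediate (not isolated)
14 | 4‑formyl‑1,3‑phenylene diacetate | CC(=O)Oc1ccc(C=O)c(OC(C)=O)c1 | intermediate (not isolated)
15 | (2E)‑3‑[2,4‑bis(acetyloxy)phenyl]‑2‑({6‑[7‑(benzyloxy)‑2‑oxo‑2H‑chromen‑8‑yl]‑2‑oxo‑2H‑chromen‑7‑yl}oxy)prop‑2‑enoic acid (2‑aryloxyacrylic acid, carboxyl cis to the aryl ring) | OC(=O)/C(Oc1cc2oc(=O)ccc2cc1-c1c(OCc2ccccc2)ccc2ccc(=O)oc12)=C\c1ccc(OC(C)=O)cc1OC(C)=O | intermediate (not isolated)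
16 | 3‑({6‑[7‑(benzyloxy)‑2‑oxo‑2H‑chromen‑8‑yl]‑2‑oxo‑2H‑chromen‑7‑yl}oxy)‑2‑oxo‑2H‑chromen‑7‑yl acetate | O=c1ccc2cc(-c3c(OCc4ccccc4)ccc4ccc(=O)oc34)c(Oc3cc4ccc(OC(C)=O)cc4oc3=O)cc2o1 | intermediate
17 | 3‑{[6‑(7‑hydroxy‑2‑oxo‑2H‑chromen‑8‑yl)‑2‑oxo‑2H‑chromen‑7‑yl]oxy}‑2‑oxo‑2H‑chromen‑7‑yl acetate | O=c1ccc2cc(-c3c(O)ccc4ccc(=O)oc34)c(Oc3cc4ccc(OC(C)=O)cc4oc3=O)cc2o1 | intermediate
18 | 7‑hydroxy‑8‑{7‑[(7‑hydroxy‑2‑oxo‑2H‑chromen‑3‑yl)oxy]‑2‑oxo‑2H‑chromen‑6‑yl}‑2H‑chromen‑2‑one | O=c1ccc2cc(-c3c(O)ccc4ccc(=O)oc34)c(Oc3cc4ccc(O)cc4oc3=O)cc2o1 | target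

**Totals**
Total step count: 10. Longest linear sequence: 8 steps (steps 1, 2, 3, 6, 7, 8, 9, 10 from compound 1); the umbelliferone branch (steps 4, 5) joins at step 6.

**Three steps most likely to fail, each with a fallback**

Step 1 (Pechmann in hot sulfuric acid; sulfonation, charring or loss of bromine can cut the yield). The fallback sets out from 12. Bromination with Br2 (1.0 equiv) in AcOH at 15 °C, para to the 2‑hydroxyl and ortho to the 4‑hydroxyl, gives 5‑bromo‑2,4‑dihydroxybenzaldehyde F1. Heating this with ethyl (triphenylphosphoranylidene)acetate in N,N‑diethylaniline at reflux gives by Wittig olefination ethyl (2Z)‑3‑(5‑bromo‑2,4‑dihydroxyphenyl)prop‑2‑enoate F2 (the E isomer formed alongside equilibrates at this temperature). This ester lactonises in the same flask and the sequence comes back to the route at 4.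

Step 6 (hindered tri‑ortho‑substituted biaryl; slow transmetalation, protodeboronation and base‑opened lactones are the dangers). The fallback sets out from 5. Stannylation with hexamethylditin and Pd(PPh3)4 in toluene at 105 °C gives tert‑butyl 2‑{[2‑oxo‑6‑(trimethylstannyl)‑2H‑chromen‑7‑yl]oxy}acetate F3. A Stille coupling of this stannane with 9 (Pd(PPh3)4, CuI, CsF, DMF, 50 °C) needs no aqueous base and no boronate, and it comes back to the route at 10.

Step 8 (Perkin condensation on the advanced acid; moderate yields, competing condensation of the aldehyde with acetic anhydride itself, poor solubility). The fallback moves the same condensation to an early stage where a moderate yield costs only cheap material. It sets out from 5.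
- TFA/CH2Cl2 gives 2‑[(6‑bromo‑2‑oxo‑2H‑chromen‑7‑yl)oxy]acetic acid F4.
- Heating this acid with 12 in Ac2O/Et3N at 120 °C forms acetic 2‑[(6‑bromo‑2‑oxo‑2H‑chromen‑7‑yl)oxy]acetic anhydride F5. Its enolate adds to diacetate 14 formed in the same flask, giving (2E)‑3‑[2,4‑bis(acetyloxy)phenyl]‑2‑[(6‑bromo‑2‑oxo‑2H‑chromen‑7‑yl)oxy]prop‑2‑enoic acid F6. Lactonisation of that acid gives 3‑[(6‑bromo‑2‑oxo‑2H‑chromen‑7‑yl)oxy]‑2‑oxo‑2H‑chromen‑7‑yl acetate F7, which crystallises.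
- Miyaura borylation (B2pin2, PdCl2(dppf), KOAc, dioxane, 90 °C) gives 2‑oxo‑3‑{[2‑oxo‑6‑(4,4,5,5‑tetramethyl‑1,3,2‑dioxaborolan‑2‑yl)‑2H‑chromen‑7‑yl]oxy}‑2H‑chromen‑7‑yl acetate F8.
- Suzuki coupling of this boronate with 9 under the step 6 conditions, followed by brief Ac2O/pyridine treatment to re‑acetylate any phenol freed by the base, comes back to the route at 16.

**Further compounds**
F1 | step 1 | 5‑bromo‑2,4‑dihydroxybenzaldehyde | O=Cc1cc(Br)c(O)cc1O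
F2 | step 1 | ethyl (2Z)‑3‑(5‑bromo‑2,4‑dihydroxyphenyl)prop‑2‑enoate | CCOC(=O)/C=C\c1cc(Br)c(O)cc1O
F3 | step 6 | tert‑butyl 2‑{[2‑oxo‑6‑(trimethylstannyl)‑2H‑chromen‑7‑yl]oxy}acetate | O=c1ccc2cc([Sn](C)(C)C)c(OCC(=O)OC(C)(C)C)cc2o1
F4 | step 8 | 2‑[(6‑bromo‑2‑oxo‑2H‑chromen‑7‑yl)oxy]acetic acid | O=c1ccc2cc(Br)c(OCC(=O)O)cc2o1
F5 | step 8 | acetic 2‑[(6‑bromo‑2‑oxo‑2H‑chromen‑7‑yl)oxy]acetic anhydride | O=c1ccc2cc(Br)c(OCC(=O)OC(C)=O)cc2o1
F6 | step 8 | (2E)‑3‑[2,4‑bis(acetyloxy)phenyl]‑2‑[(6‑bromo‑2‑oxo‑2H‑chromen‑7‑yl)oxy]prop‑2‑enoic acid | OC(=O)/C(Oc1cc2oc(=O)ccc2cc1Br)=C\c1ccc(OC(C)=O)cc1OC(C)=O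
F7 | step 8 | 3‑[(6‑bromo‑2‑oxo‑2H‑chromen‑7‑yl)oxy]‑2‑oxo‑2H‑chromen‑7‑yl acetate | O=c1ccc2cc(Br)c(Oc3cc4ccc(OC(C)=O)cc4oc3=O)cc2o1
F8 | step 8 | 2‑oxo‑3‑{[2‑oxo‑6‑(4,4,5,5‑tetramethyl‑1,3,2‑dioxaborolan‑2‑yl)‑2H‑chromen‑7‑yl]oxy}‑2H‑chromen‑7‑yl acetate | O=c1ccc2cc(B3OC(C)(C)C(C)(C)O3)c(Oc3cc4ccc(OC(C)=O)cc4oc3=O)cc2o1
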